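Each flavan unit is a pyran ring C ortho-fused to phloroglucinol ring A through the adjacent carbons C8a (bearing O1) and C4a (bearing C4), with a 5-oxygen next to C4a. The route exploits this in the top unit: ring A arrives as 3,5-bis(benzyloxy)benzyne, which inserts into an open-chain syn β-hydroxy-α-benzyloxy ketone hung on C8 of the middle unit. The chain hydroxyl adds to the distal aryne carbon (O1–C8a) and the aryl anion closes onto the ketone (C4a–C4), giving the 4-aryl-4-hydroxyflavan in one operation. Ionic reduction then sets the all-cis C4, and the same annulation–reduction pair, run from the bottom unit upward, assembles the trimer.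

Key step: step 19

Remark (assumption on the chemistry): the target is read as ent-epiafzelechin-(4β→8)-epiafzelechin-(4α→8)-(2S,3S,4R)-flavan-3,4,5,7,4'-pentol, i.e. top unit (2S,3S,4R), middle unit (2R,3R,4S), bottom unit (2S,3S,4R). Top and middle units are all-cis (H-2, H-3 and H-4 on one face); the bottom unit is 2,3-cis-3,4-trans. Flavan numbering is used within each unit; Bn = benzyl. The aryl anions formed by alkoxide addition to the aryne are drawn as their caesium compounds.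

Step 1
Reactants: 1 3,5-bis(benzyloxy)phenol
Product: 2 3,5-bis(benzyloxy)phenyl N-isopropylcarbamate
Conditions: i-PrNCO, Et3N (cat.), CH2Cl2, rt
Reagents that add atoms: isopropyl isocyanate CC(C)N=C=O
Why: Carbamoylation of the phenol by addition to the isocyanate installs a directing group for ortho-metalation that can later be removed under mild base.

Step 2
Reactants: 2 3,5-bis(benzyloxy)phenyl N-isopropylcarbamate
Product: 6 3,5-bis(benzyloxy)-2-(trimethylsilyl)phenyl N-isopropylcarbamate, via N-silyl carbamate 3 (not isolated), via aryllithium 4 (not isolated), via disilyl carbamate 5 (not isolated)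
Conditions: TMSOTf, TMEDA, Et2O, 0 °C to rt; n-BuLi, TMEDA, −78 °C; TMSCl, −78 °C to rt; aq. NaHSO4
Reagents that add atoms: chlorotrimethylsilane C[Si](C)(C)Cl
Why: Directed ortho-metalation: after in situ N-silylation the carbamate directs lithiation to C2 (both ortho positions are equivalent and each is also flanked by a benzyloxy group), the silyl quench gives the aryl silane and the N–Si bond is hydrolysed on work-up.

Step 3
Reactants: 6 3,5-bis(benzyloxy)-2-(trimethylsilyl)phenyl N-isopropylcarbamate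
Product: 8 3,5-bis(benzyloxy)-2-(trimethylsilyl)phenyl trifluoromethanesulfonate, via silylphenol 7 (not isolated)
Conditions: DBU, Et2NH, MeCN, 40 °C; then PhNTf2, rt
Reagents that add atoms: N-phenylbis(trifluoromethanesulfonimide) O=S(=O)(N(c1ccccc1)S(=O)(=O)C(F)(F)F)C(F)(F)F
Why: Base-induced E1cB cleavage of the carbamate (the isocyanate is scavenged by Et2NH) frees the phenoxide, which is triflated in the same flask to give the 2-silylaryl triflate aryne precursor.

Step 4
Reactants: 9 (R)-4-benzyloxazolidin-2-one; 10 (benzyloxy)acetyl chloride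
Product: 11 (R)-4-benzyl-3-[(benzyloxy)acetyl]oxazolidin-2-one
Conditions: Et3N, DMAP (cat.), CH2Cl2, 0 °C to rt
Reagents that add atoms: none
Why: N-Acylation of the oxazolidinone by the acid chloride under nucleophilic catalysis leaves the auxiliary stereocentre untouched.

Step 5
Reactants: 11 (R)-4-benzyl-3-[(benzyloxy)acetyl]oxazolidin-2-one; 12 4-(benzyloxy)benzaldehyde
Product: 14 (R)-4-benzyl-3-[(2R,3S)-2-(benzyloxy)-3-[4-(benzyloxy)phenyl]-3-hydroxypropanoyl]oxazolidin-2-one, via boron enolate 13 (not isolated)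
Conditions: Bu2BOTf, Et3N, CH2Cl2, −78 to 0 °C; then 12, −78 to 0 °C; pH 7 buffer, MeOH, H2O2
Reagents that add atoms: none
Why: Evans syn-aldol reaction: the Z-boron enolate reacts through a chair (Zimmerman–Traxler) transition state on the enolate face away from the auxiliary benzyl group, which should set both new centres as the (2R,3S) syn adduct with the α-oxygen benzylated and the β-hydroxyl free.

Step 6
Reactants: 14 (R)-4-benzyl-3-[(2R,3S)-2-(benzyloxy)-3-[4-(benzyloxy)phenyl]-3-hydroxypropanoyl]oxazolidin-2-one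
Product: 15 (2R,3S)-2-(benzyloxy)-3-[4-(benzyloxy)phenyl]-3-hydroxy-N-methoxy-N-methylpropanamide
Conditions: MeONHMe·HCl, AlMe3, CH2Cl2, −20 to 0 °C
Reagents that add atoms: N,O-dimethylhydroxylamine hydrochloride Cl.CNOC
Why: Aluminium-amide transamination (Weinreb amide formation), assisted by the free β-hydroxyl, releases the auxiliary without touching either stereocentre.

Step 7
Reactants: 15 (2R,3S)-2-(benzyloxy)-3-[4-(benzyloxy)phenyl]-3-hydroxy-N-methoxy-N-methylpropanamide
Product: 16 (2R,3S)-2-(benzyloxy)-3-[4-(benzyloxy)phenyl]-3-hydroxypropanal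
Conditions: i-Bu2AlH, THF, −78 °C; aq. potassium sodium tartrate
Reagents that add atoms: none
Why: Weinreb amide reduction stops at the aldehyde because the chelated aluminium hemiaminal collapses only on work-up, and the low temperature should preserve the α-stereocentre.

Step 8
Reactants: 16 (2R,3S)-2-(benzyloxy)-3-[4-(benzyloxy)phenyl]-3-hydroxypropanal; 8 3,5-bis(benzyloxy)-2-(trimethylsilyl)phenyl trifluoromethanesulfonate
Product: 19 (2S,3S)-3,5,7-tris(benzyloxy)-2-[4-(benzyloxy)phenyl]chroman-4-ol (2,3-cis; C4 epimers), via aryne 17 (not isolated), via arylcaesium 18 (not isolated)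
Conditions: CsF, MeCN–toluene, 0 °C to rt
Reagents that add atoms: none
Why: Proposed new method: fluoride releases aryne 17 from 8, the free hydroxyl of 16 adds to the aryne carbon remote from the flanking benzyloxy group to give aryl anion 18, and 18, which sits next to that benzyloxy group, closes onto the aldehyde (6-exo-trig) before it is protonated; C2 and C3 are carried over unchanged because the C2–O bond is never broken (syn aldol gives the 2,3-cis flavan), the C4 carbinol needs no control, and the closest known reaction types are O–H insertion of aliphatic alcohols into arynes and the aryne annulation of salicylaldehydes and salicylate esters to xanthenols and xanthones.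

Step 9
Reactants: 19 (2S,3S)-3,5,7-tris(benzyloxy)-2-[4-(benzyloxy)phenyl]chroman-4-ol
Product: 20 3,5,7,4'-tetra-O-benzyl-ent-epiafzelechin [(2S,3S)-3,5,7-tris(benzyloxy)-2-[4-(benzyloxy)phenyl]chroman]
Conditions: Et3SiH (excess), TFA, CH2Cl2, −20 to 0 °C
Reagents that add atoms: none
Why: Kursanov–Parnes ionic hydrogenation: acid ionises the benzylic C4 carbinol to the ring-A-stabilised cation, which the excess silane should reduce before it can arylate another flavan, so both C4 epimers converge on the methylene compound.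

Step 10
Reactants: 20 3,5,7,4'-tetra-O-benzyl-ent-epiafzelechin
Product: 21 8-bromo-3,5,7,4'-tetra-O-benzyl-ent-epiafzelechin
Conditions: NBS, CH2Cl2, −78 to 0 °C
Reagents that add atoms: N-bromosuccinimide O=C1CCC(=O)N1Br
Why: Electrophilic aromatic bromination should take place at C8, the more accessible free position of the 5,7-dialkoxy ring A (C6 lies between two benzyloxy groups), the selectivity established for benzylated flavan-3-ols.

Step 11
Reactants: 22 (S)-4-benzyloxazolidin-2-one; 10 (benzyloxy)acetyl chloride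
Product: 23 (S)-4-benzyl-3-[(benzyloxy)acetyl]oxazolidin-2-one
Conditions: Et3N, DMAP (cat.), CH2Cl2, 0 °C to rt
Reagents that add atoms: none
Why: N-Acylation as in step 4, here with the enantiomeric auxiliary.

Step 12
Reactants: 23 (S)-4-benzyl-3-[(benzyloxy)acetyl]oxazolidin-2-one; 12 4-(benzyloxy)benzaldehyde
Product: 25 (S)-4-benzyl-3-[(2S,3R)-2-(benzyloxy)-3-[4-(benzyloxy)phenyl]-3-hydroxypropanoyl]oxazolidin-2-one, via boron enolate 24 (not isolated)
Conditions: Bu2BOTf, Et3N, CH2Cl2, −78 to 0 °C; then 12, −78 to 0 °C; pH 7 buffer, MeOH, H2O2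
Reagents that add atoms: none
Why: Evans syn-aldol reaction as in step 5, the (S)-auxiliary now directing the aldehyde to the opposite enolate face to give the (2S,3R) syn adduct.

Step 13
Reactants: 25 (S)-4-benzyl-3-[(2S,3R)-2-(benzyloxy)-3-[4-(benzyloxy)phenyl]-3-hydroxypropanoyl]oxazolidin-2-one
Product: 26 (2S,3R)-2-(benzyloxy)-3-[4-(benzyloxy)phenyl]-3-hydroxy-N-methoxy-N-methylpropanamide
Conditions: MeONHMe·HCl, AlMe3, CH2Cl2, −20 to 0 °C
Reagents that add atoms: N,O-dimethylhydroxylamine hydrochloride Cl.CNOC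
Why: Weinreb amide formation by aluminium-amide transamination as in step 6, with no change at the stereocentres.

Step 14
Reactants: 21 8-bromo-3,5,7,4'-tetra-O-benzyl-ent-epiafzelechin; 26 (2S,3R)-2-(benzyloxy)-3-[4-(benzyloxy)phenyl]-3-hydroxy-N-methoxy-N-methylpropanamide
Product: 29 8-[(2S,3R)-2-(benzyloxy)-3-[4-(benzyloxy)phenyl]-3-hydroxypropanoyl]-3,5,7,4'-tetra-O-benzyl-ent-epiafzelechin, via aryllithium 27 (not isolated), via magnesium alkoxide 28 (not isolated)
Conditions: 21, t-BuLi (2 equiv), THF, −78 °C; then 28 (from 26, i-PrMgCl, THF, −78 °C), −78 to −30 °C; aq. NH4Cl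
Reagents that add atoms: none
Why: Bromine–lithium exchange followed by the Weinreb ketone synthesis: the chelated tetrahedral adduct prevents over-addition, the pre-formed alkoxide masks the free hydroxyl, and the α-stereocentre should survive the kinetic low-temperature conditions.

Step 15
Reactants: 29 8-[(2S,3R)-2-(benzyloxy)-3-[4-(benzyloxy)phenyl]-3-hydroxypropanoyl]-3,5,7,4'-tetra-O-benzyl-ent-epiafzelechin; 8 3,5-bis(benzyloxy)-2-(trimethylsilyl)phenyl trifluoromethanesulfonate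
Product: 31 4-hydroxy-3,5,7,4'-tetra-O-benzylepiafzelechin-(4→8)-3,5,7,4'-tetra-O-benzyl-ent-epiafzelechin (C4 carbinol epimers of the new unit), via arylcaesium 30 (not isolated)
Conditions: CsF, MeCN–toluene, 0 °C to rt
Reagents that add atoms: none
Why: Proposed new method: fluoride sets aryne 17 free from a further portion of 8 as in step 8, the only free hydroxyl of 29 adds to its distal carbon to give aryl anion 30, and 30 closes 6-exo-trig onto the aryl ketone, giving the tertiary 4-aryl carbinol with C2 and C3 of the new unit carried over from the aldol (C2–O bond unbroken, so 2R with 2,3-cis) and a C4 centre that needs no control; the closest known types are alcohol O–H insertion into arynes and the aryne annulation of salicylaldehydes and salicylate esters.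

Step 16
Reactants: 31 4-hydroxy-3,5,7,4'-tetra-O-benzylepiafzelechin-(4→8)-3,5,7,4'-tetra-O-benzyl-ent-epiafzelechin
Product: 32 3,5,7,4'-tetra-O-benzylepiafzelechin-(4α→8)-3,5,7,4'-tetra-O-benzyl-ent-epiafzelechin
Conditions: Bu3SnH, TFA, CH2Cl2, 0 °C
Reagents that add atoms: none
Why: Ionic reduction: both carbinol epimers give the same doubly benzylic C4 cation, and hydride should be delivered anti to the axial C3 benzyloxy group and the C2 aryl, placing H-4 cis to H-2 and H-3 (all-cis), the face on which nucleophiles enter C4 cations of 2,3-cis flavan-3-ol derivatives and the course established for tin hydride reductions of 4-arylflavan-4-ols.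

Step 17
Reactants: 32 3,5,7,4'-tetra-O-benzylepiafzelechin-(4α→8)-3,5,7,4'-tetra-O-benzyl-ent-epiafzelechin
Product: 33 8-bromo-3,5,7,4'-tetra-O-benzylepiafzelechin-(4α→8)-3,5,7,4'-tetra-O-benzyl-ent-epiafzelechin (bromine on C8 of the upper unit, the future middle unit)
Conditions: NBS (1 equiv), CH2Cl2, −78 to 0 °C
Reagents that add atoms: N-bromosuccinimide O=C1CCC(=O)N1Br
Why: Electrophilic bromination should select the single free C8 position (flanked by O1 and one benzyloxy group) over the two C6 positions, each of which lies between two benzyloxy groups.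

Step 18
Reactants: 33 8-bromo-3,5,7,4'-tetra-O-benzylepiafzelechin-(4α→8)-3,5,7,4'-tetra-O-benzyl-ent-epiafzelechin; 15 (2R,3S)-2-(benzyloxy)-3-[4-(benzyloxy)phenyl]-3-hydroxy-N-methoxy-N-methylpropanamide
Product: 36 8-[(2R,3S)-2-(benzyloxy)-3-[4-(benzyloxy)phenyl]-3-hydroxypropanoyl]-3,5,7,4'-tetra-O-benzylepiafzelechin-(4α→8)-3,5,7,4'-tetra-O-benzyl-ent-epiafzelechin, via aryllithium 34 (not isolated), via magnesium alkoxide 35 (not isolated)
Conditions: 33, t-BuLi (2 equiv), THF, −78 °C; then 35 (from 15, i-PrMgCl, THF, −78 °C), −78 to −30 °C; aq. NH4Cl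
Reagents that add atoms: none
Why: Bromine–lithium exchange and Weinreb ketone synthesis as in step 14 attach the (2R,3S) aldol chain to C8 of the middle unit without over-addition or loss of the α-stereocentre.

Step 19
Reactants: 36 8-[(2R,3S)-2-(benzyloxy)-3-[4-(benzyloxy)phenyl]-3-hydroxypropanoyl]-3,5,7,4'-tetra-O-benzylepiafzelechin-(4α→8)-3,5,7,4'-tetra-O-benzyl-ent-epiafzelechin; 8 3,5-bis(benzyloxy)-2-(trimethylsilyl)phenyl trifluoromethanesulfonate
Product: 38 4-hydroxy-3,5,7,4'-tetra-O-benzyl-ent-epiafzelechin-(4→8)-3,5,7,4'-tetra-O-benzylepiafzelechin-(4α→8)-3,5,7,4'-tetra-O-benzyl-ent-epiafzelechin (C4 carbinol epimers of the top unit), via arylcaesium 37 (not isolated)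
Conditions: CsF, MeCN–toluene, 0 °C to rt
Reagents that add atoms: none
Why: Proposed new method: CsF sets 3,5-bis(benzyloxy)benzyne 17 free from a further portion of 8 as in step 8, the only free hydroxyl of 36 (the benzylic hydroxyl of the chain, the future O1 on C2 of the top unit) adds to the aryne carbon remote from the flanking benzyloxy group (O1–C8a) to give aryl anion 37, and 37, which sits next to that benzyloxy group, adds to the C4 ketone (C4a–C4) before it is protonated. The closest known reaction types are the O–H insertion of aliphatic alcohols into arynes and the aryne annulation of salicylaldehydes and salicylate esters to xanthenols and xanthones (nucleophilic addition, then intramolecular carbonyl capture); the tandem on an aliphatic β-hydroxy ketone is the new element. The pyran ring C of the top unit closes in the 6-exo-trig mode. C2 and C3 of the top unit are not made here but carried over from the Evans aldol: the C2–O bond is never broken, so the syn aldol becomes the 2,3-cis flavan. The new C4 carbinol centre needs no control because it is erased in step 20. The step needs aryne regioselectivity, secured by the inductive and distortion effect of the benzyloxy group next to the aryne, and chemoselectivity, secured by 36 having a single O–H and by mild alkoxide-free conditions that disfavour retro-aldol cleavage.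

Step 20
Reactants: 38 4-hydroxy-3,5,7,4'-tetra-O-benzyl-ent-epiafzelechin-(4→8)-3,5,7,4'-tetra-O-benzylepiafzelechin-(4α→8)-3,5,7,4'-tetra-O-benzyl-ent-epiafzelechin
Product: 39 3,5,7,4'-tetra-O-benzyl-ent-epiafzelechin-(4β→8)-3,5,7,4'-tetra-O-benzylepiafzelechin-(4α→8)-3,5,7,4'-tetra-O-benzyl-ent-epiafzelechin
Conditions: Bu3SnH, TFA, CH2Cl2, 0 °C
Reagents that add atoms: none
Why: Ionic reduction as in step 16: the C4 cation of the top unit should accept hydride on the face opposite its C2 aryl and axial C3 benzyloxy group, giving the all-cis (2S,3S,4R) top unit from either carbinol epimer.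

Step 21
Reactants: 39 3,5,7,4'-tetra-O-benzyl-ent-epiafzelechin-(4β→8)-3,5,7,4'-tetra-O-benzylepiafzelechin-(4α→8)-3,5,7,4'-tetra-O-benzyl-ent-epiafzelechin
Product: 40 dodeca-O-benzyl ent-epiafzelechin-(4β→8)-epiafzelechin-(4α→8)-(2S,3S,4R)-flavan-3,4,5,7,4'-pentol (free hydroxyl at C4 of the bottom unit, trans to its C3 benzyloxy group)
Conditions: DDQ, CH2Cl2–H2O, rt
Reagents that add atoms: water O
Why: DDQ benzylic oxidation by hydride abstraction should occur at the only C4 methylene (bottom unit), the two methine C4–H bonds being shielded between ortho-disubstituted aryl rings, and water should capture the cation anti to the axial C3 benzyloxy group, giving the 3,4-trans carbinol as known for benzylated 2,3-cis flavan-3-ols.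

Step 22
Reactants: 40 dodeca-O-benzyl ent-epiafzelechin-(4β→8)-epiafzelechin-(4α→8)-(2S,3S,4R)-flavan-3,4,5,7,4'-pentol
Product: 41 ent-epiafzelechin-(4β→8)-epiafzelechin-(4α→8)-(2S,3S,4R)-flavan-3,4,5,7,4'-pentol (target)
Conditions: H2 (1 atm), Pd(OH)2/C, THF–MeOH–H2O, rt
Reagents that add atoms: none
Why: Catalytic hydrogenolysis should cleave all twelve benzyl ethers under neutral conditions, under which the free C4 carbinol is expected to survive because its C–O cleavage needs acid assistance.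

Compound list
1 | 3,5-bis(benzyloxy)phenol | Oc1cc(OCc2ccccc2)cc(OCc2ccccc2)c1 | starting material
2 | 3,5-bis(benzyloxy)phenyl N-isopropylcarbamate | CC(C)NC(=O)Oc1cc(OCc2ccccc2)cc(OCc2ccccc2)c1 | intermediate
3 | 3,5-bis(benzyloxy)phenyl N-isopropyl-N-(trimethylsilyl)carbamate (not isolated) | CC(C)N([Si](C)(C)C)C(=O)Oc1cc(OCc2ccccc2)cc(OCc2ccccc2)c1 | intermediate
4 | 2-lithio derivative of 3 (not isolated) | CC(C)N([Si](C)(C)C)C(=O)Oc1cc(OCc2ccccc2)cc(OCc2ccccc2)c1[Li] | intermediate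
5 | 3,5-bis(benzyloxy)-2-(trimethylsilyl)phenyl N-isopropyl-N-(trimethylsilyl)carbamate (not isolated) | CC(C)N([Si](C)(C)C)C(=O)Oc1cc(OCc2ccccc2)cc(OCc2ccccc2)c1[Si](C)(C)C | intermediate
6 | 3,5-bis(benzyloxy)-2-(trimethylsilyl)phenyl N-isopropylcarbamate | CC(C)NC(=O)Oc1cc(OCc2ccccc2)cc(OCc2ccccc2)c1[Si](C)(C)C | intermediate
7 | 3,5-bis(benzyloxy)-2-(trimethylsilyl)phenol (not isolated) | C[Si](C)(C)c1c(O)cc(OCc2ccccc2)cc1OCc1ccccc1 | intermediate
8 | 3,5-bis(benzyloxy)-2-(trimethylsilyl)phenyl trifluoromethanesulfonate | C[Si](C)(C)c1c(OS(=O)(=O)C(F)(F)F)cc(OCc2ccccc2)cc1OCc1ccccc1 | intermediate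
9 | (R)-4-benzyloxazolidin-2-one | O=C1N[C@H](Cc2ccccc2)CO1 | starting material
10 | (benzyloxy)acetyl chloride | O=C(Cl)COCc1ccccc1 | starting material
11 | (R)-4-benzyl-3-[(benzyloxy)acetyl]oxazolidin-2-one | O=C1OC[C@@H](Cc2ccccc2)N1C(=O)COCc1ccccc1 | intermediate
12 | 4-(benzyloxy)benzaldehyde | O=Cc1ccc(OCc2ccccc2)cc1 | starting material
13 | Z-dibutylboron enolate of 11 (not isolated) | CCCCB(CCCC)O/C(=C\OCc1ccccc1)N1C(=O)OC[C@H]1Cc1ccccc1 | intermediate
14 | (R)-4-benzyl-3-[(2R,3S)-2-(benzyloxy)-3-[4-(benzyloxy)phenyl]-3-hydroxypropanoyl]oxazolidin-2-one | O=C1OC[C@@H](Cc2ccccc2)N1C(=O)[C@H](OCc1ccccc1)[C@@H](O)c1ccc(OCc2ccccc2)cc1 | intermediate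
15 | (2R,3S)-2-(benzyloxy)-3-[4-(benzyloxy)phenyl]-3-hydroxy-N-methoxy-N-methylpropanamide | CON(C)C(=O)[C@H](OCc1ccccc1)[C@@H](O)c1ccc(OCc2ccccc2)cc1 | intermediate
16 | (2R,3S)-2-(benzyloxy)-3-[4-(benzyloxy)phenyl]-3-hydroxypropanal | O=C[C@H](OCc1ccccc1)[C@@H](O)c1ccc(OCc2ccccc2)cc1 | intermediate
17 | 3,5-bis(benzyloxy)benzyne (1,2-didehydro-3,5-bis(benzyloxy)benzene; not isolated) | O(Cc1ccccc1)C1=CC(OCc2ccccc2)=CC#C1 | intermediate
18 | (2R,3S)-2-(benzyloxy)-3-[4-(benzyloxy)phenyl]-3-[3,5-bis(benzyloxy)-2-caesiophenoxy]propanal (aryl anion drawn as its caesium compound; not isolated) | O=C[C@H](OCc1ccccc1)[C@@H](Oc1cc(OCc2ccccc2)cc(OCc2ccccc2)c1[Cs])c1ccc(OCc2ccccc2)cc1 | intermediate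
19 | (2S,3S)-3,5,7-tris(benzyloxy)-2-[4-(benzyloxy)phenyl]chroman-4-ol, 2,3-cis, mixture of C4 epimers | c1c(OCc2ccccc2)cc(OCc2ccccc2)c2c1O[C@@H](c1ccc(OCc3ccccc3)cc1)[C@@H](OCc1ccccc1)C2O | intermediate
20 | 3,5,7,4'-tetra-O-benzyl-ent-epiafzelechin, (2S,3S)-3,5,7-tris(benzyloxy)-2-[4-(benzyloxy)phenyl]chroman | c1c(OCc2ccccc2)cc(OCc2ccccc2)c2c1O[C@@H](c1ccc(OCc3ccccc3)cc1)[C@@H](OCc1ccccc1)C2 | intermediate
21 | 8-bromo-3,5,7,4'-tetra-O-benzyl-ent-epiafzelechin | Brc1c(OCc2ccccc2)cc(OCc2ccccc2)c2c1O[C@@H](c1ccc(OCc3ccccc3)cc1)[C@@H](OCc1ccccc1)C2 | intermediate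
22 | (S)-4-benzyloxazolidin-2-one | O=C1N[C@@H](Cc2ccccc2)CO1 | starting material
23 | (S)-4-benzyl-3-[(benzyloxy)acetyl]oxazolidin-2-one | O=C1OC[C@H](Cc2ccccc2)N1C(=O)COCc1ccccc1 | intermediate
24 | Z-dibutylboron enolate of 23 (not isolated) | CCCCB(CCCC)O/C(=C\OCc1ccccc1)N1C(=O)OC[C@@H]1Cc1ccccc1 | intermediate
25 | (S)-4-benzyl-3-[(2S,3R)-2-(benzyloxy)-3-[4-(benzyloxy)phenyl]-3-hydroxypropanoyl]oxazolidin-2-one | O=C1OC[C@H](Cc2ccccc2)N1C(=O)[C@@H](OCc1ccccc1)[C@H](O)c1ccc(OCc2ccccc2)cc1 | intermediate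
26 | (2S,3R)-2-(benzyloxy)-3-[4-(benzyloxy)phenyl]-3-hydroxy-N-methoxy-N-methylpropanamide | CON(C)C(=O)[C@@H](OCc1ccccc1)[C@H](O)c1ccc(OCc2ccccc2)cc1 | intermediate
27 | 8-lithio-3,5,7,4'-tetra-O-benzyl-ent-epiafzelechin (not isolated) | [Li]c1c(OCc2ccccc2)cc(OCc2ccccc2)c2c1O[C@@H](c1ccc(OCc3ccccc3)cc1)[C@@H](OCc1ccccc1)C2 | intermediate
28 | chloromagnesium alkoxide of 26 (not isolated) | CON(C)C(=O)[C@@H](OCc1ccccc1)[C@H](O[Mg]Cl)c1ccc(OCc2ccccc2)cc1 | intermediate
29 | 8-[(2S,3R)-2-(benzyloxy)-3-[4-(benzyloxy)phenyl]-3-hydroxypropanoyl]-3,5,7,4'-tetra-O-benzyl-ent-epiafzelechin | O=C(c1c(OCc2ccccc2)cc(OCc2ccccc2)c2c1O[C@@H](c1ccc(OCc3ccccc3)cc1)[C@@H](OCc1ccccc1)C2)[C@@H](OCc1ccccc1)[C@H](O)c1ccc(OCc2ccccc2)cc1 | intermediate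
30 | 8-[(2S,3R)-2-(benzyloxy)-3-[4-(benzyloxy)phenyl]-3-[3,5-bis(benzyloxy)-2-caesiophenoxy]propanoyl]-3,5,7,4'-tetra-O-benzyl-ent-epiafzelechin (aryl anion drawn as its caesium compound; not isolated) | O=C(c1c(OCc2ccccc2)cc(OCc2ccccc2)c2c1O[C@@H](c1ccc(OCc3ccccc3)cc1)[C@@H](OCc1ccccc1)C2)[C@@H](OCc1ccccc1)[C@H](Oc1cc(OCc2ccccc2)cc(OCc2ccccc2)c1[Cs])c1ccc(OCc2ccccc2)cc1 | intermediate
31 | dimeric carbinol: 4-hydroxy-3,5,7,4'-tetra-O-benzylepiafzelechin (2R, 2,3-cis, C4 carbinol unassigned) bonded through C4 to C8 of 3,5,7,4'-tetra-O-benzyl-ent-epiafzelechin | C(c1ccccc1)Oc1ccc([C@H]2Oc3cc(OCc4ccccc4)cc(OCc4ccccc4)c3C(O)(c3c(OCc4ccccc4)cc(OCc4ccccc4)c4c3O[C@@H](c3ccc(OCc5ccccc5)cc3)[C@@H](OCc3ccccc3)C4)[C@H]2OCc2ccccc2)cc1 | intermediate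
32 | 3,5,7,4'-tetra-O-benzylepiafzelechin-(4α→8)-3,5,7,4'-tetra-O-benzyl-ent-epiafzelechin (upper unit 2R,3R with H-2, H-3, H-4 all cis; lower unit 2S,3S) | C(c1ccccc1)Oc1ccc([C@H]2Oc3cc(OCc4ccccc4)cc(OCc4ccccc4)c3[C@@H](c3c(OCc4ccccc4)cc(OCc4ccccc4)c4c3O[C@@H](c3ccc(OCc5ccccc5)cc3)[C@@H](OCc3ccccc3)C4)[C@H]2OCc2ccccc2)cc1 | intermediate
33 | 8-bromo-3,5,7,4'-tetra-O-benzylepiafzelechin-(4α→8)-3,5,7,4'-tetra-O-benzyl-ent-epiafzelechin (bromine on C8 of the upper unit, the future middle unit) | C(c1ccccc1)Oc1ccc([C@H]2Oc3c(Br)c(OCc4ccccc4)cc(OCc4ccccc4)c3[C@@H](c3c(OCc4ccccc4)cc(OCc4ccccc4)c4c3O[C@@H](c3ccc(OCc5ccccc5)cc3)[C@@H](OCc3ccccc3)C4)[C@H]2OCc2ccccc2)cc1 | intermediate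
34 | 8-lithio analogue of the bromide of step 17 (lithium on C8 of the middle unit; not isolated) | C(c1ccccc1)Oc1ccc([C@H]2Oc3c([Li])c(OCc4ccccc4)cc(OCc4ccccc4)c3[C@@H](c3c(OCc4ccccc4)cc(OCc4ccccc4)c4c3O[C@@H](c3ccc(OCc5ccccc5)cc3)[C@@H](OCc3ccccc3)C4)[C@H]2OCc2ccccc2)cc1 | intermediate
35 | chloromagnesium alkoxide of 15 (not isolated) | CON(C)C(=O)[C@H](OCc1ccccc1)[C@@H](O[Mg]Cl)c1ccc(OCc2ccccc2)cc1 | intermediate
36 | 8-[(2R,3S)-2-(benzyloxy)-3-[4-(benzyloxy)phenyl]-3-hydroxypropanoyl]-3,5,7,4'-tetra-O-benzylepiafzelechin-(4α→8)-3,5,7,4'-tetra-O-benzyl-ent-epiafzelechin (acyl group on C8 of the middle unit) | C(c1ccccc1)Oc1ccc([C@H]2Oc3c(C(=O)[C@H](OCc4ccccc4)[C@@H](O)c4ccc(OCc5ccccc5)cc4)c(OCc4ccccc4)cc(OCc4ccccc4)c3[C@@H](c3c(OCc4ccccc4)cc(OCc4ccccc4)c4c3O[C@@H](c3ccc(OCc5ccccc5)cc3)[C@@H](OCc3ccccc3)C4)[C@H]2OCc2ccccc2)cc1 | intermediate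
37 | 8-[(2R,3S)-2-(benzyloxy)-3-[4-(benzyloxy)phenyl]-3-[3,5-bis(benzyloxy)-2-caesiophenoxy]propanoyl]-3,5,7,4'-tetra-O-benzylepiafzelechin-(4α→8)-3,5,7,4'-tetra-O-benzyl-ent-epiafzelechin (aryl anion drawn as its caesium compound; not isolated) | C(c1ccccc1)Oc1ccc([C@H]2Oc3c(C(=O)[C@H](OCc4ccccc4)[C@@H](Oc4cc(OCc5ccccc5)cc(OCc5ccccc5)c4[Cs])c4ccc(OCc5ccccc5)cc4)c(OCc4ccccc4)cc(OCc4ccccc4)c3[C@@H](c3c(OCc4ccccc4)cc(OCc4ccccc4)c4c3O[C@@H](c3ccc(OCc5ccccc5)cc3)[C@@H](OCc3ccccc3)C4)[C@H]2OCc2ccccc2)cc1 | intermediate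
38 | trimeric carbinol: 4-hydroxy-3,5,7,4'-tetra-O-benzyl-ent-epiafzelechin (2S, 2,3-cis, C4 carbinol unassigned) bonded through C4 to C8 of the middle unit of the benzylated (4α→8) dimer | C(c1ccccc1)Oc1ccc([C@H]2Oc3c(c(OCc4ccccc4)cc(OCc4ccccc4)c3C3(O)c4c(OCc5ccccc5)cc(OCc5ccccc5)cc4O[C@@H](c4ccc(OCc5ccccc5)cc4)[C@H]3OCc3ccccc3)[C@@H](c3c(OCc4ccccc4)cc(OCc4ccccc4)c4c3O[C@@H](c3ccc(OCc5ccccc5)cc3)[C@@H](OCc3ccccc3)C4)[C@H]2OCc2ccccc2)cc1 | intermediate
39 | dodeca-O-benzyl ent-epiafzelechin-(4β→8)-epiafzelechin-(4α→8)-ent-epiafzelechin (top 2S,3S, all-cis; middle 2R,3R, all-cis; bottom 2S,3S) | C(c1ccccc1)Oc1ccc([C@H]2Oc3c(c(OCc4ccccc4)cc(OCc4ccccc4)c3[C@H]3c4c(OCc5ccccc5)cc(OCc5ccccc5)cc4O[C@@H](c4ccc(OCc5ccccc5)cc4)[C@H]3OCc3ccccc3)[C@@H](c3c(OCc4ccccc4)cc(OCc4ccccc4)c4c3O[C@@H](c3ccc(OCc5ccccc5)cc3)[C@@H](OCc3ccccc3)C4)[C@H]2OCc2ccccc2)cc1 | intermediate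
40 | dodeca-O-benzyl ent-epiafzelechin-(4β→8)-epiafzelechin-(4α→8)-(2S,3S,4R)-flavan-3,4,5,7,4'-pentol (free hydroxyl at C4 of the bottom unit, trans to its C3 benzyloxy group) | C(c1ccccc1)Oc1ccc([C@H]2Oc3c(c(OCc4ccccc4)cc(OCc4ccccc4)c3[C@H]3c4c(OCc5ccccc5)cc(OCc5ccccc5)cc4O[C@@H](c4ccc(OCc5ccccc5)cc4)[C@H]3OCc3ccccc3)[C@@H](c3c(OCc4ccccc4)cc(OCc4ccccc4)c4c3O[C@@H](c3ccc(OCc5ccccc5)cc3)[C@@H](OCc3ccccc3)[C@@H]4O)[C@H]2OCc2ccccc2)cc1 | intermediate
41 | CNP0159291.1: ent-epiafzelechin-(4β→8)-epiafzelechin-(4α→8)-(2S,3S,4R)-flavan-3,4,5,7,4'-pentol; top (2S,3S,4R), middle (2R,3R,4S), bottom (2S,3S,4R) | Oc1ccc([C@H]2Oc3c(c(O)cc(O)c3[C@H]3c4c(O)cc(O)cc4O[C@@H](c4ccc(O)cc4)[C@H]3O)[C@@H](c3c(O)cc(O)c4c3O[C@@H](c3ccc(O)cc3)[C@@H](O)[C@@H]4O)[C@H]2O)cc1 | target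

Total step count: 22 steps.
Longest linear sequence: 16 steps (steps 4–10, then 14–22).

Steps most likely to fail

Step 19 (key step). The aryl anion may be protonated before it reaches the hindered, doubly ortho-substituted aryl ketone, leaving a simple aryl ether. Fluoride may also trigger retro-aldol cleavage or α-epimerisation of 36 before the hydroxyl has added. The fallback sets out from carbinol 19 and bromide 33 and returns at 38. Dess–Martin oxidation of 19 gives (2S,3R)-2,3-cis-3,5,7-tris(benzyloxy)-2-[4-(benzyloxy)phenyl]chroman-4-one F1, the 4-ketone of tetra-O-benzyl-ent-epiafzelechin. Aryllithium 34, made from 33 with t-BuLi in THF at −78 °C, is then added to F1. This aryllithium addition to a flavan-4-one is established chemistry for 4→8 linked flavan dimers and gives the same tertiary carbinol 38, which goes on to step 20.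

Step 8. The α-benzyloxy aldehyde 16 may epimerise at its α-carbon or fragment by retro-aldol reaction under fluoride before annulation, and its carbonyl may compete for the aryne. The fallback sets out from 16 and returns at 19. 1,3,5-Trifluorobenzene is treated with benzyl alcohol and NaH in NMP to give 1,3-bis(benzyloxy)-5-fluorobenzene F2. Ortho-lithiation between fluorine and a benzyloxy group (n-BuLi, THF, −78 °C) gives 2,4-bis(benzyloxy)-6-fluorophenyllithium F3. F3, used in excess because one equivalent is spent on the free hydroxyl, is added to 16 in THF at −78 °C to give the fluoro diol 1-[2,4-bis(benzyloxy)-6-fluorophenyl]-2-(benzyloxy)-3-[4-(benzyloxy)phenyl]propane-1,3-diol F4 (C1 epimers, C2 and C3 as in 16). KH in DMF then closes the pyran ring by intramolecular aromatic nucleophilic substitution of fluoride by the C3 alkoxide, the only one that can reach the fluorinated carbon through a six-membered ring. This is a known ring closure for benzyloxy-substituted fluoroarenes and gives 19.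

Step 15. As in step 19, the aryl anion may be quenched before ring closure and 29 may suffer base-induced retro-aldol cleavage. The fallback sets out from Weinreb amide 26 and bromide 21 and returns at 31. Aryllithium F3, prepared as in the fallback to step 8, is added to magnesium alkoxide 28 (from 26) to give the fluoroaryl ketone (2S,3R)-1-[2,4-bis(benzyloxy)-6-fluorophenyl]-2-(benzyloxy)-3-[4-(benzyloxy)phenyl]-3-hydroxypropan-1-one F5. K2CO3 in DMF closes the ring by substitution of the carbonyl-activated fluoride to give (2R,3S)-2,3-cis-3,5,7-tris(benzyloxy)-2-[4-(benzyloxy)phenyl]chroman-4-one F6. Aryllithium 27 (from 21, t-BuLi, THF, −78 °C) is added to F6 to give carbinol 31, which goes on to step 16.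

Further compounds
F1 | step 19 | (2S,3R)-2,3-cis-3,5,7-tris(benzyloxy)-2-[4-(benzyloxy)phenyl]chroman-4-one | O=C1c2c(OCc3ccccc3)cc(OCc3ccccc3)cc2O[C@@H](c2ccc(OCc3ccccc3)cc2)[C@H]1OCc1ccccc1
F2 | step 8 | 1,3-bis(benzyloxy)-5-fluorobenzene | Fc1cc(OCc2ccccc2)cc(OCc2ccccc2)c1
F3 | step 8 | 2,4-bis(benzyloxy)-6-fluorophenyllithium | [Li]c1c(F)cc(OCc2ccccc2)cc1OCc1ccccc1
F4 | step 8 | 1-[2,4-bis(benzyloxy)-6-fluorophenyl]-2-(benzyloxy)-3-[4-(benzyloxy)phenyl]propane-1,3-diol (C1 epimers; C2 and C3 as in 16) | OC(c1c(F)cc(OCc2ccccc2)cc1OCc1ccccc1)[C@H](OCc1ccccc1)[C@@H](O)c1ccc(OCc2ccccc2)cc1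
F5 | step 15 | (2S,3R)-1-[2,4-bis(benzyloxy)-6-fluorophenyl]-2-(benzyloxy)-3-[4-(benzyloxy)phenyl]-3-hydroxypropan-1-one | O=C(c1c(F)cc(OCc2ccccc2)cc1OCc1ccccc1)[C@@H](OCc1ccccc1)[C@H](O)c1ccc(OCc2ccccc2)cc1
F6 | step 15 | (2R,3S)-2,3-cis-3,5,7-tris(benzyloxy)-2-[4-(benzyloxy)phenyl]chroman-4-one | O=C1c2c(OCc3ccccc3)cc(OCc3ccccc3)cc2O[C@H](c2ccc(OCc3ccccc3)cc2)[C@@H]1OCc1ccccc1
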